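**Plan**
- Retrosynthesis: the C12–OOH bond is cut first (peroxide SN2 on a 12S propargylic mesylate), then C13=C16/C14=C15 (ethene–alkyne metathesis) and C12–C13 (acetylide opening of an 8α,12-lactone). The O6/O7/O8 triad is traced back to a 6-oxo-7-ene.
- The decalin is then cut at C5–C10 and C6–C7 together. In ring B the C8 carbinol/C9 methine pair is the trace of a C8=C9 double bond, and C5(H)–C6(O) is the trace of an enal dienophile whose formyl group on C6 serves as a ketene equivalent. C1–C4 of ring A are the tether, so the precursor is an acyclic trienal.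
- Forward: acetylacetone and tert-butyl bromoacetate give an (E)-enol triflate; B-alkyl Suzuki coupling (C1–C10) with the borane from 2,2-dimethylpent-4-enal, methylenation and oxidation give the trienal. One intramolecular Diels–Alder reaction closes rings A and B, followed by ring B oxidation, lactone, side chain.
- Stereochemistry: C5/C10 from a chiral amine catalyst and the endo transition state; C9 by α-face protonation; C6 by α-face hydride; C7 by hydroxyl-directed epoxidation; C8 by backside lactonisation; C12 by asymmetric transfer hydrogenation followed by SN2 inversion.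

Key step: step 8

Remark: labdane numbering is used for positions (C1–C10 decalin, C11–C16 side chain, C17 on C8, C20 on C10; α = face of H-5, β = face of the C10 methyl); compound 21 is drawn as the open hydroxy ynone although part of it may sit as a cyclic hemiketal.

Step 1
Reactants: 1 pentane-2,4-dione; 2 tert-butyl bromoacetate
Product: 3 tert-butyl 3-acetyl-4-oxopentanoate
Conditions: K2CO3, acetone, reflux
Reagents that add atoms: none
Why: C-alkylation of the β-diketone enolate with a reactive α-bromo ester (classical 1,3-dicarbonyl alkylation) installs C11/C12 as a masked carboxyl group.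

Step 2
Reactants: 3 tert-butyl 3-acetyl-4-oxopentanoate
Product: 4 tert-butyl (3E)-3-acetyl-4-(trifluoromethylsulfonyloxy)pent-3-enoate
Conditions: Tf2O, aq. Me4NOH, hexanes, 5 °C
Reagents that add atoms: trifluoromethanesulfonic anhydride, O=S(=O)(OS(=O)(=O)C(F)(F)F)C(F)(F)F
Why: O-triflation of the non-chelated ammonium enolate under biphasic conditions should give the (E)-enol triflate (enolate oxygen anti to the remaining acetyl group), which fixes the later C9=C10 geometry.

Step 3
Reactants: 5 2,2-dimethylpent-4-enal; 6 triethyl phosphonoacetate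
Product: 7 ethyl (2E)-4,4-dimethylhepta-2,6-dienoate
Conditions: NaH, THF, 0 °C to rt
Reagents that add atoms: none
Why: Horner–Wadsworth–Emmons olefination of the neopentyl aldehyde with a stabilised phosphonate gives the (E)-enoate that becomes C5=C6 and the formyl carbon.

Step 4
Reactants: 7 ethyl (2E)-4,4-dimethylhepta-2,6-dienoate
Product: 8 (2E)-4,4-dimethylhepta-2,6-dien-1-ol
Conditions: i-Bu2AlH, CH2Cl2, −78 °C
Reagents that add atoms: none
Why: 1,2-reduction of the enoate by the aluminium hydride gives the allylic alcohol without touching either double bond.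

Step 5
Reactants: 8 (2E)-4,4-dimethylhepta-2,6-dien-1-ol; 4 tert-butyl (3E)-3-acetyl-4-(trifluoromethylsulfonyloxy)pent-3-enoate
Product: 10 tert-butyl (3E,9E)-3-acetyl-11-hydroxy-4,8,8-trimethylundeca-3,9-dienoate, via B-alkyl-9-BBN borane 9 (not isolated)
Conditions: 9-BBN (2.2 equiv), THF, 0 °C to rt; then 4, PdCl2(dppf) (5 mol%), AsPh3, Cs2CO3, DMF/H2O, rt
Reagents that add atoms: none
Why: anti-Markovnikov hydroboration of the unhindered terminal alkene followed by B-alkyl Suzuki–Miyaura coupling, which should proceed with retention of the triflate geometry, forms C1–C10 and places the tether trans to the acetyl group.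

Step 6
Reactants: 10 tert-butyl (3E,9E)-3-acetyl-11-hydroxy-4,8,8-trimethylundeca-3,9-dienoate
Product: 11 tert-butyl (3E,9E)-11-hydroxy-4,8,8-trimethyl-3-(prop-1-en-2-yl)undeca-3,9-dienoate
Conditions: Zn, CH2Br2, TiCl4, THF (pre-formed reagent); then 10, CH2Cl2, 0 °C to rt
Reagents that add atoms: dibromomethane, BrCBr
Why: Takai–Lombardo methylenation is non-basic, so the enolisable ketone and the skipped ester are not isomerised, and it converts the acetyl group into the C7=C8 half of the diene while tolerating ester and hydroxyl.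

Step 7
Reactants: 11 tert-butyl (3E,9E)-11-hydroxy-4,8,8-trimethyl-3-(prop-1-en-2-yl)undeca-3,9-dienoate
Product: 12 tert-butyl (3E,9E)-4,8,8-trimethyl-11-oxo-3-(prop-1-en-2-yl)undeca-3,9-dienoate
Conditions: MnO2, CH2Cl2, rt
Reagents that add atoms: none
Why: chemoselective MnO2 oxidation of the allylic alcohol gives the (E)-enal dienophile without touching the diene.

Step 8
Reactants: 12 tert-butyl (3E,9E)-4,8,8-trimethyl-11-oxo-3-(prop-1-en-2-yl)undeca-3,9-dienoate
Product: 13 tert-butyl 6α-formyl-13,14,15,16-tetranorlabd-8-en-12-oate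
Conditions: (2S,5S)-5-benzyl-2-tert-butyl-3-methylimidazolidin-4-one·CF3CO2H (20 mol%), MeCN/H2O (98:2), 0 °C to rt
Reagents that add atoms: none
Why: Condensation of the enal with the secondary-amine catalyst gives an (E)-iminium ion whose lowered LUMO lets the tethered 2-methyl-1,3-diene add across C5=C6 in an asynchronous [4+2] event (C5–C10 leading, charge spread over C7–C8–C9), and hydrolysis returns the aldehyde; the closest known reaction type is the imidazolidinone-catalysed type 1 intramolecular Diels–Alder reaction of 2,8,10-trienals. Ring A closes as a six-membered carbocycle through the C5–C10 bond across the four-atom C1–C4 tether (fused mode, tether in a chair), and ring B is the cyclohexene of the cycloaddition itself (C6–C7 plus C5–C10). C5 is controlled by the catalyst, whose benzyl group covers one face of the iminium π system so that the diene adds to the other; C10 follows from the endo transition state with the tether exo on C5 and outside on C10, which puts the inside C20 methyl anti to H-5 (trans fusion); C6 (formyl α) follows from suprafacial addition to the (E)-enal and is erased in step 9. The step needs trans over cis fusion and a single π face: the (E)-geometry of C9=C10 set in steps 2 and 5 puts the tether outside, iminium activation favours the endo mode, and the gem-dimethyl group at C4 biases the tether toward the reactive fold. Only the fused regiochemistry is within reach of a four-atom tether, so no regioisomer is expected.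

Step 9
Reactants: 13 tert-butyl 6α-formyl-13,14,15,16-tetranorlabd-8-en-12-oate
Product: 16 tert-butyl 6-oxo-13,14,15,16-tetranorlabd-7-en-12-oate, via piperidine enamine 14 (not isolated), via deconjugated ketone 15 (not isolated)
Conditions: piperidine, 4 Å MS, PhH, 60 °C; then CuCl (10 mol%), O2, MeCN, 0 °C; then DBU, CH2Cl2, rt
Reagents that add atoms: dioxygen, O=O
Why: copper-catalysed oxygenative cleavage of the aldehyde enamine (nor-ketone synthesis) removes the formyl carbon, and base-mediated conjugation then moves the double bond to C7=C8 with γ-protonation of C9 on the α face, anti to the C10 methyl, while the trans ring fusion at C5 is the stable one.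

Step 10
Reactants: 16 tert-butyl 6-oxo-13,14,15,16-tetranorlabd-7-en-12-oate
Product: 17 tert-butyl 6β-hydroxy-13,14,15,16-tetranorlabd-7-en-12-oate
Conditions: NaBH4, CeCl3·7H2O, MeOH, −40 °C
Reagents that add atoms: none
Why: Luche 1,2-reduction delivers hydride to the α face of C6 because the β face is blocked by the axial methyl groups on C4 and C10, giving the axial 6β-alcohol.

Step 11
Reactants: 17 tert-butyl 6β-hydroxy-13,14,15,16-tetranorlabd-7-en-12-oate
Product: 18 tert-butyl 7β,8β-epoxy-6β-hydroxy-13,14,15,16-tetranorlabdan-12-oate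
Conditions: VO(acac)2 (5 mol%), t-BuOOH, CH2Cl2, 0 °C to rt
Reagents that add atoms: tert-butyl hydroperoxide, CC(C)(C)OO
Why: hydroxyl-directed vanadium-catalysed epoxidation delivers oxygen syn to the pseudoaxial 6β-hydroxyl, so the epoxide forms on the otherwise hindered β face and sets the 7β-oxygen.

Step 12
Reactants: 18 tert-butyl 7β,8β-epoxy-6β-hydroxy-13,14,15,16-tetranorlabdan-12-oate
Product: 19 6β,7β-dihydroxy-13,14,15,16-tetranorlabdan-8α,12-olide
Conditions: CF3CO2H, CH2Cl2, −20 to 0 °C
Reagents that add atoms: none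
Why: acid-promoted epoxy-ester lactonisation, in which the ester carbonyl opens the protonated epoxide at tertiary C8 from the α face (5-exo, inversion) and the tert-butyl group leaves as isobutene, sets 8α-O/8β-CH3, frees the 7β-hydroxyl and masks O8 and C12 in one trans-fused γ-lactone.

Step 13
Reactants: 19 6β,7β-dihydroxy-13,14,15,16-tetranorlabdan-8α,12-olide; 20 ethynyltrimethylsilane
Product: 21 6β,7β,8α-trihydroxy-14-trimethylsilyl-15,16-dinorlabd-13-yn-12-one
Conditions: 20, n-BuLi, THF, −78 °C; then 19, −78 to −20 °C; aq. NH4Cl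
Reagents that add atoms: none
Why: addition of the lithium acetylide (in excess, to cover the two hydroxyls) to the γ-lactone stops at the lithium lactolate and releases the hydroxy ynone on work-up, forming C12–C13.

Step 14
Reactants: 21 6β,7β,8α-trihydroxy-14-trimethylsilyl-15,16-dinorlabd-13-yn-12-one
Product: 22 6β-hydroxy-7β,8α-bis(triethylsilyloxy)-14-trimethylsilyl-15,16-dinorlabd-13-yn-12-one
Conditions: Et3SiOTf (2.5 equiv), 2,6-lutidine, CH2Cl2, −78 to 0 °C
Reagents that add atoms: triethylsilyl trifluoromethanesulfonate, CC[Si](CC)(CC)OS(=O)(=O)C(F)(F)F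
Why: silyl triflate silylation caps the secondary 7-hydroxyl and the tertiary 8-hydroxyl, which could otherwise cyclise onto C12 later, while the 6β-hydroxyl, flanked by three syn-axial methyl groups, is expected to stay free.

Step 15
Reactants: 22 6β-hydroxy-7β,8α-bis(triethylsilyloxy)-14-trimethylsilyl-15,16-dinorlabd-13-yn-12-one
Product: 23 (12S)-7β,8α-bis(triethylsilyloxy)-14-trimethylsilyl-15,16-dinorlabd-13-yne-6β,12-diol
Conditions: Ru[(S,S)-TsNCHPhCHPhNH](p-cymene) (2 mol%), i-PrOH, rt
Reagents that add atoms: none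
Why: asymmetric transfer hydrogenation of the alkynyl ketone under catalyst control, with the alkyne as the π-recognised group, should give the 12S propargylic alcohol.

Step 16
Reactants: 23 (12S)-7β,8α-bis(triethylsilyloxy)-14-trimethylsilyl-15,16-dinorlabd-13-yne-6β,12-diol
Product: 24 (12S)-6β-hydroxy-7β,8α-bis(triethylsilyloxy)-14-trimethylsilyl-15,16-dinorlabd-13-yn-12-yl methanesulfonate
Conditions: MsCl, Et3N, CH2Cl2, −20 °C
Reagents that add atoms: methanesulfonyl chloride, CS(=O)(=O)Cl
Why: sulfene-type mesylation takes the only accessible hydroxyl (C12), the 6β-hydroxyl being too hindered, and keeps the C12 configuration.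

Step 17
Reactants: 25 2,3-dimethylbut-2-ene
Product: 26 2-methoxyprop-2-yl hydroperoxide
Conditions: O3, MeOH/CH2Cl2, −78 °C
Reagents that add atoms: ozone, [O-][O+]=O; methanol, CO
Why: ozonolysis in methanol traps the carbonyl oxide as the α-methoxy hydroperoxide, a masked form of hydrogen peroxide.

Step 18
Reactants: 24 (12S)-6β-hydroxy-7β,8α-bis(triethylsilyloxy)-14-trimethylsilyl-15,16-dinorlabd-13-yn-12-yl methanesulfonate; 26 2-methoxyprop-2-yl hydroperoxide
Product: 27 (12R)-12-(2-methoxyprop-2-ylperoxy)-7β,8α-bis(triethylsilyloxy)-14-trimethylsilyl-15,16-dinorlabd-13-yn-6β-ol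
Conditions: 26 (3 equiv), CsOH·H2O (2 equiv), DMF, 0 °C
Reagents that add atoms: none
Why: SN2 displacement of the secondary propargylic sulfonate by the caesium peroxide (an α-effect nucleophile) with inversion sets 12R and leaves the hydroperoxide masked as a base-stable peroxyketal; any loss of the alkyne silyl group here is of no consequence because step 19 removes it anyway.

Step 19
Reactants: 27 (12R)-12-(2-methoxyprop-2-ylperoxy)-7β,8α-bis(triethylsilyloxy)-14-trimethylsilyl-15,16-dinorlabd-13-yn-6β-ol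
Product: 28 (12R)-12-(2-methoxyprop-2-ylperoxy)-15,16-dinorlabd-13-yne-6β,7β,8α-triol
Conditions: Bu4NF, AcOH (1:1), THF, 0 °C to rt
Reagents that add atoms: none
Why: fluoride-mediated desilylation cleaves both Si–O bonds and the Si–C(sp) bond, and the acetic acid buffer protects the base-sensitive propargylic peroxide.

Step 20
Reactants: 28 (12R)-12-(2-methoxyprop-2-ylperoxy)-15,16-dinorlabd-13-yne-6β,7β,8α-triol
Product: 29 (12R)-7β-acetoxy-12-(2-methoxyprop-2-ylperoxy)-15,16-dinorlabd-13-yne-6β,8α-diol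
Conditions: Ac2O, pyridine, 0 °C
Reagents that add atoms: acetic anhydride, CC(=O)OC(C)=O
Why: acylation should select the equatorial secondary 7β-hydroxyl over the hindered axial 6β-hydroxyl and the tertiary 8α-hydroxyl, with the peroxide still masked.

Step 21
Reactants: 29 (12R)-7β-acetoxy-12-(2-methoxyprop-2-ylperoxy)-15,16-dinorlabd-13-yne-6β,8α-diol; 30 ethene
Product: 31 (12R)-7β-acetoxy-12-(2-methoxyprop-2-ylperoxy)labda-13(16),14-diene-6β,8α-diol
Conditions: ethene (1 atm), second-generation Grubbs catalyst RuCl2(=CHPh)(PCy3)(H2IMes) (10 mol%), CH2Cl2, rt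
Reagents that add atoms: none
Why: ruthenium-carbene enyne cross-metathesis of the terminal alkyne with ethene builds the 2-substituted buta-1,3-diene (C16 and C15 from ethene) and is expected to tolerate the free hydroxyls and the dialkyl peroxide.

Step 22
Reactants: 31 (12R)-7β-acetoxy-12-(2-methoxyprop-2-ylperoxy)labda-13(16),14-diene-6β,8α-diol
Product: 32 (12R)-7β-acetoxy-12-hydroperoxylabda-13(16),14-diene-6β,8α-diol, (5S,6S,7S,8S,9R,10S,12R)
Conditions: AcOH/THF/H2O (4:2:1), rt
Reagents that add atoms: none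
Why: mild acid hydrolysis of the peroxyketal frees the hydroperoxide without breaking the C12–O bond, so 12R is kept and acetate, diene and alcohols are untouched.

**Compound list**
1 | pentane-2,4-dione | CC(=O)CC(C)=O | starting material
2 | tert-butyl bromoacetate | BrCC(=O)OC(C)(C)C | starting material
3 | tert-butyl 3-acetyl-4-oxopentanoate | CC(=O)C(CC(=O)OC(C)(C)C)C(C)=O | intermediate
4 | tert-butyl (3E)-3-acetyl-4-(trifluoromethylsulfonyloxy)pent-3-enoate | FC(F)(F)S(=O)(=O)O/C(C)=C(\CC(=O)OC(C)(C)C)C(C)=O | intermediate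
5 | 2,2-dimethylpent-4-enal | C=CCC(C)(C)C=O | starting material
6 | triethyl phosphonoacetate | CCOC(=O)CP(=O)(OCC)OCC | starting material
7 | ethyl (2E)-4,4-dimethylhepta-2,6-dienoate | CCOC(=O)/C=C/C(C)(C)CC=C | intermediate
8 | (2E)-4,4-dimethylhepta-2,6-dien-1-ol | OC/C=C/C(C)(C)CC=C | intermediate
9 | 9-{(5E)-4,4-dimethyl-7-[(9-borabicyclo[3.3.1]nonan-9-yl)oxy]hept-5-en-1-yl}-9-borabicyclo[3.3.1]nonane | C1CCC2CCCC1B2OC/C=C/C(C)(C)CCCB1C2CCCC1CCC2 | intermediate
10 | tert-butyl (3E,9E)-3-acetyl-11-hydroxy-4,8,8-trimethylundeca-3,9-dienoate | OC/C=C/C(C)(C)CCC/C(C)=C(\CC(=O)OC(C)(C)C)C(C)=O | intermediate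
11 | tert-butyl (3E,9E)-11-hydroxy-4,8,8-trimethyl-3-(prop-1-en-2-yl)undeca-3,9-dienoate | OC/C=C/C(C)(C)CCC/C(C)=C(\CC(=O)OC(C)(C)C)C(C)=C | intermediate
12 | tert-butyl (3E,9E)-4,8,8-trimethyl-11-oxo-3-(prop-1-en-2-yl)undeca-3,9-dienoate | O=C/C=C/C(C)(C)CCC/C(C)=C(\CC(=O)OC(C)(C)C)C(C)=C | intermediate
13 | tert-butyl 6α-formyl-13,14,15,16-tetranorlabd-8-en-12-oate (H-5 α, CH3-10 β) | CC(C)(C)OC(=O)CC1=C(C)C[C@H](C=O)[C@H]2C(C)(C)CCC[C@@]21C | intermediate
14 | tert-butyl 6-(piperidin-1-ylmethylidene)-13,14,15,16-tetranorlabd-8-en-12-oate | CC(C)(C)OC(=O)CC1=C(C)CC(=CN3CCCCC3)[C@H]2C(C)(C)CCC[C@@]21C | intermediate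
15 | tert-butyl 6-oxo-13,14,15,16-tetranorlabd-8-en-12-oate | CC(C)(C)OC(=O)CC1=C(C)CC(=O)[C@H]2C(C)(C)CCC[C@@]21C | intermediate
16 | tert-butyl 6-oxo-13,14,15,16-tetranorlabd-7-en-12-oate (H-9 α) | CC(C)(C)OC(=O)C[C@H]1C(C)=CC(=O)[C@H]2C(C)(C)CCC[C@@]21C | intermediate
17 | tert-butyl 6β-hydroxy-13,14,15,16-tetranorlabd-7-en-12-oate | CC(C)(C)OC(=O)C[C@H]1C(C)=C[C@@H](O)[C@H]2C(C)(C)CCC[C@@]21C | intermediate
18 | tert-butyl 7β,8β-epoxy-6β-hydroxy-13,14,15,16-tetranorlabdan-12-oate | CC(C)(C)OC(=O)C[C@H]1[C@@]3(C)O[C@H]3[C@@H](O)[C@H]2C(C)(C)CCC[C@@]21C | intermediate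
19 | 6β,7β-dihydroxy-13,14,15,16-tetranorlabdan-8α,12-olide | O=C1C[C@H]2[C@](C)(O1)[C@@H](O)[C@@H](O)[C@H]3C(C)(C)CCC[C@@]32C | intermediate
20 | ethynyltrimethylsilane | C#C[Si](C)(C)C | starting material
21 | 6β,7β,8α-trihydroxy-14-trimethylsilyl-15,16-dinorlabd-13-yn-12-one | C[Si](C)(C)C#CC(=O)C[C@H]1[C@](C)(O)[C@@H](O)[C@@H](O)[C@H]2C(C)(C)CCC[C@@]21C | intermediate
22 | 6β-hydroxy-7β,8α-bis(triethylsilyloxy)-14-trimethylsilyl-15,16-dinorlabd-13-yn-12-one | C[Si](C)(C)C#CC(=O)C[C@H]1[C@](C)(O[Si](CC)(CC)CC)[C@@H](O[Si](CC)(CC)CC)[C@@H](O)[C@H]2C(C)(C)CCC[C@@]21C | intermediate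
23 | (12S)-7β,8α-bis(triethylsilyloxy)-14-trimethylsilyl-15,16-dinorlabd-13-yne-6β,12-diol | C[Si](C)(C)C#C[C@H](C[C@H]1[C@](C)(O[Si](CC)(CC)CC)[C@@H](O[Si](CC)(CC)CC)[C@@H](O)[C@H]2C(C)(C)CCC[C@@]21C)O | intermediate
24 | (12S)-6β-hydroxy-7β,8α-bis(triethylsilyloxy)-14-trimethylsilyl-15,16-dinorlabd-13-yn-12-yl methanesulfonate | C[Si](C)(C)C#C[C@H](C[C@H]1[C@](C)(O[Si](CC)(CC)CC)[C@@H](O[Si](CC)(CC)CC)[C@@H](O)[C@H]2C(C)(C)CCC[C@@]21C)OS(C)(=O)=O | intermediate
25 | 2,3-dimethylbut-2-ene | CC(C)=C(C)C | starting material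
26 | 2-methoxyprop-2-yl hydroperoxide | COC(C)(C)OO | intermediate
27 | (12R)-12-(2-methoxyprop-2-ylperoxy)-7β,8α-bis(triethylsilyloxy)-14-trimethylsilyl-15,16-dinorlabd-13-yn-6β-ol | C[Si](C)(C)C#C[C@@H](C[C@H]1[C@](C)(O[Si](CC)(CC)CC)[C@@H](O[Si](CC)(CC)CC)[C@@H](O)[C@H]2C(C)(C)CCC[C@@]21C)OOC(C)(C)OC | intermediate
28 | (12R)-12-(2-methoxyprop-2-ylperoxy)-15,16-dinorlabd-13-yne-6β,7β,8α-triol | C#C[C@@H](C[C@H]1[C@](C)(O)[C@@H](O)[C@@H](O)[C@H]2C(C)(C)CCC[C@@]21C)OOC(C)(C)OC | intermediate
29 | (12R)-7β-acetoxy-12-(2-methoxyprop-2-ylperoxy)-15,16-dinorlabd-13-yne-6β,8α-diol | C#C[C@@H](C[C@H]1[C@](C)(O)[C@@H](OC(C)=O)[C@@H](O)[C@H]2C(C)(C)CCC[C@@]21C)OOC(C)(C)OC | intermediate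
30 | ethene | C=C | starting material
31 | (12R)-7β-acetoxy-12-(2-methoxyprop-2-ylperoxy)labda-13(16),14-diene-6β,8α-diol | C=CC(=C)[C@@H](C[C@H]1[C@](C)(O)[C@@H](OC(C)=O)[C@@H](O)[C@H]2C(C)(C)CCC[C@@]21C)OOC(C)(C)OC | intermediate
32 | (12R)-7β-acetoxy-12-hydroperoxylabda-13(16),14-diene-6β,8α-diol, (5S,6S,7S,8S,9R,10S,12R) | C=CC(=C)[C@@H](C[C@H]1[C@](C)(O)[C@@H](OC(C)=O)[C@@H](O)[C@H]2C(C)(C)CCC[C@@]21C)OO | target

Total step count: 22. Longest linear sequence: 19 steps (steps 1, 2, 5–16, 18–22; the branch through steps 3 and 4 is equally long).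

**Steps most likely to fail**

Step 8. The bond between the neopentyl β-carbon C5 and the fully substituted diene terminus C10 may form too slowly under iminium activation, or the stepwise pathway may end in proton loss instead of ring closure, and any uncatalysed background reaction would erode face selectivity. Fallback (auxiliary-controlled, Lewis-acid-promoted cycloaddition), setting out from 12 and returning at 13: Pinnick oxidation (NaClO2, NaH2PO4, 2-methylbut-2-ene) gives (2E,8E)-11-tert-butoxy-4,4,8-trimethyl-11-oxo-9-(prop-1-en-2-yl)undeca-2,8-dienoic acid F1. Its mixed pivalic anhydride is acylated onto lithiated (S)-4-benzyloxazolidin-2-one to give the N-enoyl imide F2. Me2AlCl in CH2Cl2 at −30 °C (chelated imide, endo mode, diene on the face away from the benzyl group) should give the trans-fused cycloadduct imide F3. LiBH4 in wet Et2O then removes the auxiliary to give tert-butyl 6α-(hydroxymethyl)-13,14,15,16-tetranorlabd-8-en-12-oate F4, and Dess–Martin periodinane oxidises it to 13.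

Step 12. Attack on C8 from the α face demands a diequatorial-type trajectory. Full ionisation at C8 could instead be followed by hydride shift from C7, proton loss, or lactone closure on the β face, and incomplete face selectivity in the directed epoxidation of step 11 would add to the problem. Fallback (dihydroxylation and redox inversion at C7), setting out from 17 and returning at 19: OsO4 (cat.)/N-methylmorpholine N-oxide adds to the α face (anti to the 6β-hydroxyl and the C10 methyl) to give tert-butyl 6β,7α,8α-trihydroxy-13,14,15,16-tetranorlabdan-12-oate F5. Bu2SnO in refluxing MeOH forms the 7α,8α-O-dibutylstannylene acetal F6, which Br2 oxidises at the secondary carbinol to tert-butyl 6β,8α-dihydroxy-7-oxo-13,14,15,16-tetranorlabdan-12-oate F7. CF3CO2H closes 6β-hydroxy-7-oxo-13,14,15,16-tetranorlabdan-8α,12-olide F8, and NaBH4 (hydride on the α face) gives 19.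

Step 18. The peroxide anion may act as a base (E2 toward the conjugated enyne) or attack the alkyne terminus (SN2′ to an allenyl peroxide). The propargylic peroxide may also fragment under base (Kornblum–DeLaMare type), or a silyl ether may be lost and O7 or O8 may then close onto C12. Fallback (photo-oxygenation of a 12,14-diene), setting out from 19 and returning at 32: i-Bu2AlH reduces the lactone to the lactol 6β,7β-dihydroxy-8α,12-epoxy-13,14,15,16-tetranorlabdan-12-ol F9. Wittig reaction with 2-(triphenylphosphoranylidene)propanal gives (12E)-6β,7β,8α-trihydroxy-15-norlabd-12-en-14-al F10, and methylenetriphenylphosphorane gives (12E)-labda-12,14-diene-6β,7β,8α-triol F11. Ac2O/pyridine gives (12E)-7β-acetoxylabda-12,14-diene-6β,8α-diol F12. A Schenck ene reaction (O2, hν, tetraphenylporphyrin, CH2Cl2, 0 °C) with hydrogen abstraction from the C16 methyl should then give 32 together with its C12 epimer, from which it must be separated. This detour gives up reagent control at C12 and also bypasses steps 13 to 21.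

Further compounds
F1 | step 8 | (2E,8E)-11-tert-butoxy-4,4,8-trimethyl-11-oxo-9-(prop-1-en-2-yl)undeca-2,8-dienoic acid | OC(=O)/C=C/C(C)(C)CCC/C(C)=C(\CC(=O)OC(C)(C)C)C(C)=C
F2 | step 8 | tert-butyl (3E,9E)-11-[(4S)-4-benzyl-2-oxooxazolidin-3-yl]-4,8,8-trimethyl-11-oxo-3-(prop-1-en-2-yl)undeca-3,9-dienoate | O=C1OC[C@H](Cc2ccccc2)N1C(=O)/C=C/C(C)(C)CCC/C(C)=C(\CC(=O)OC(C)(C)C)C(C)=C
F3 | step 8 | tert-butyl 6α-{[(4S)-4-benzyl-2-oxooxazolidin-3-yl]carbonyl}-13,14,15,16-tetranorlabd-8-en-12-oate | CC(C)(C)OC(=O)CC1=C(C)C[C@H](C(=O)N3C(=O)OC[C@@H]3Cc3ccccc3)[C@H]2C(C)(C)CCC[C@@]21C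
F4 | step 8 | tert-butyl 6α-(hydroxymethyl)-13,14,15,16-tetranorlabd-8-en-12-oate | CC(C)(C)OC(=O)CC1=C(C)C[C@H](CO)[C@H]2C(C)(C)CCC[C@@]21C
F5 | step 12 | tert-butyl 6β,7α,8α-trihydroxy-13,14,15,16-tetranorlabdan-12-oate | CC(C)(C)OC(=O)C[C@H]1[C@](C)(O)[C@H](O)[C@@H](O)[C@H]2C(C)(C)CCC[C@@]21C
F6 | step 12 | 7α,8α-O-dibutylstannylene acetal of F5 | CC(C)(C)OC(=O)C[C@H]1[C@]4(C)O[Sn](CCCC)(CCCC)O[C@@H]4[C@@H](O)[C@H]2C(C)(C)CCC[C@@]21C
F7 | step 12 | tert-butyl 6β,8α-dihydroxy-7-oxo-13,14,15,16-tetranorlabdan-12-oate | CC(C)(C)OC(=O)C[C@H]1[C@](C)(O)C(=O)[C@@H](O)[C@H]2C(C)(C)CCC[C@@]21C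
F8 | step 12 | 6β-hydroxy-7-oxo-13,14,15,16-tetranorlabdan-8α,12-olide | O=C1C[C@H]2[C@](C)(O1)C(=O)[C@@H](O)[C@H]3C(C)(C)CCC[C@@]32C
F9 | step 18 | 6β,7β-dihydroxy-8α,12-epoxy-13,14,15,16-tetranorlabdan-12-ol (lactol, both anomers) | OC1C[C@H]2[C@](C)(O1)[C@@H](O)[C@@H](O)[C@H]3C(C)(C)CCC[C@@]32C
F10 | step 18 | (12E)-6β,7β,8α-trihydroxy-15-norlabd-12-en-14-al | O=C/C(C)=C/C[C@H]1[C@](C)(O)[C@@H](O)[C@@H](O)[C@H]2C(C)(C)CCC[C@@]21C
F11 | step 18 | (12E)-labda-12,14-diene-6β,7β,8α-triol | C=C/C(C)=C/C[C@H]1[C@](C)(O)[C@@H](O)[C@@H](O)[C@H]2C(C)(C)CCC[C@@]21C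
F12 | step 18 | (12E)-7β-acetoxylabda-12,14-diene-6β,8α-diol | C=C/C(C)=C/C[C@H]1[C@](C)(O)[C@@H](OC(C)=O)[C@@H](O)[C@H]2C(C)(C)CCC[C@@]21C
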